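## Retrosynthetic overview

Positions follow plakortolide numbering: C1 lactone carbonyl, C3 and C6 carry the peroxide, C4 carries the lactone oxygen.

1. C13=C14 is made last by Horner–Wadsworth–Emmons olefination of a C13 aldehyde (from a primary bromide), so the diene never meets the radical peroxidation.
2. The 1,2-dioxane (second ring) closes by oxa-Michael addition of a C6 tertiary hydroperoxide onto the butenolide; cis fusion sets C3. The hydroperoxide comes from cobalt-catalysed hydroperoxysilylation of a C6 methylidene group.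
3. The C6 methylidene comes from a C6 ketone, which is unmasked from a secondary nitro group (Nef).
4. Key C4–C5 bond: the γ-carbon of α-angelica lactone (first ring, bought) adds to a 2-nitroalk-1-ene used as an α-keto cation (enolonium) equivalent, in a catalytic asymmetric vinylogous Michael addition that sets C4.
5. The nitroalkene comes from 1,8-dibromooctane, nitrite and formaldehyde.

Assumption: the sense of induction in step 3 is confirmed by a trial run, and whichever pseudo-enantiomeric catalyst (quinine- or quinidine-derived) gives the (5S)-butenolide is used.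

## Route

Step 1
Reactants: 1 1,8-dibromooctane
Product: 2 8-bromo-1-nitrooctane
Conditions: NaNO2 (0.33 equiv), phloroglucinol, DMF, rt; excess 1 recovered
Reagents that add atoms: sodium nitrite, [Na+].[O-]N=O
Why: Kornblum nitration, an SN2 displacement of one primary bromide by nitrite through nitrogen, kept at the mono stage by the threefold excess of the symmetric dibromide; no stereocentre is formed.

Step 2
Reactants: 2 8-bromo-1-nitrooctane
Product: 5 9-bromo-2-nitronon-1-ene, via nitro alcohol 3 (not isolated), via mesylate 4 (not isolated)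
Conditions: (CH2O)n, KOtBu (5 mol%), THF, 0 °C to rt; then MsCl, i-Pr2NEt, −20 to 0 °C
Reagents that add atoms: formaldehyde (from paraformaldehyde), C=O
Why: Henry (nitroaldol) addition of the nitronate to formaldehyde followed by mesylation and E1cB loss of methanesulfonate gives the 2-nitroalk-1-ene that serves as the α-keto cation equivalent in the key step; no stereocentre remains.

Step 3
Reactants: 5 9-bromo-2-nitronon-1-ene; 6 α-angelica lactone (5-methylfuran-2(3H)-one)
Product: 7 (5S)-5-(9-bromo-2-nitrononyl)-5-methylfuran-2(5H)-one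
Conditions: 6 (2 equiv), 1-[3,5-bis(trifluoromethyl)phenyl]-3-(9-deoxy-epi-quinin-9-yl)thiourea or 1-[3,5-bis(trifluoromethyl)phenyl]-3-(9-deoxy-epi-quinidin-9-yl)thiourea (10 mol%, whichever pseudo-enantiomer gives the drawn configuration), CH2Cl2, −40 °C, slow addition of 5
Reagents that add atoms: none
Why: Proposed new method: the quinuclidine nitrogen deprotonates 6 to its dienolate while the thiourea hydrogen-bonds the nitro group, so the γ-carbon attacks the unhindered CH2 terminus of 5 from the face left open in the chiral ion pair and the oxygen-bearing quaternary carbon is set as S in one step, joining two carbons that are both normally nucleophilic; the closest known reaction type is the organocatalytic asymmetric vinylogous Michael addition of deconjugated butenolides to β-substituted nitroalkenes.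

Step 4
Reactants: 7 (5S)-5-(9-bromo-2-nitrononyl)-5-methylfuran-2(5H)-one
Product: 8 (5S)-5-(9-bromo-2-oxononyl)-5-methylfuran-2(5H)-one
Conditions: TiCl3 (20% in aq. HCl, 5 equiv), DME, rt, 24 h
Reagents that add atoms: water, O
Why: Reductive Nef reaction under McMurry conditions turns the secondary nitro group into the ketone under acidic, base-free conditions that avoid β-elimination of the lactone carboxylate and leave the bromide, the butenolide and the quaternary centre untouched, the nitro-bearing stereocentre being erased.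

Step 5
Reactants: 8 (5S)-5-(9-bromo-2-oxononyl)-5-methylfuran-2(5H)-one
Product: 9 (5S)-5-(9-bromo-2-methylidenenonyl)-5-methylfuran-2(5H)-one
Conditions: Zn, CH2Br2, TiCl4, THF/CH2Cl2, 0 °C to rt
Reagents that add atoms: dibromomethane, BrCBr
Why: Takai–Lombardo methylenation uses a non-basic zinc/titanium methylidene reagent that converts the ketone into the 1,1-disubstituted alkene without touching the lactone and without E1cB opening of the β-acyloxy ketone; no new stereocentre.

Step 6
Reactants: 9 (5S)-5-(9-bromo-2-methylidenenonyl)-5-methylfuran-2(5H)-one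
Product: 10 (5S)-5-{9-bromo-2-methyl-2-[(triethylsilyl)peroxy]nonyl}-5-methylfuran-2(5H)-one
Conditions: Co(thd)2 [cobalt bis(2,2,6,6-tetramethylheptane-3,5-dionate)] (10 mol%), O2 (1 atm), Et3SiH, ClCH2CH2Cl, rt
Reagents that add atoms: dioxygen, O=O; triethylsilane, CC[SiH](CC)CC
Why: Mukaiyama–Isayama hydroperoxysilylation, in which a cobalt hydride transfers a hydrogen atom to the terminal CH2 of the electron-rich 1,1-disubstituted alkene (faster than to the electron-poor butenolide), the tertiary radical traps O2 and the cobalt peroxide is silylated; the new peroxide-bearing carbon forms without facial control as a roughly 1:1 pair of epimers that is carried on.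

Step 7
Reactants: 10 (5S)-5-{9-bromo-2-methyl-2-[(triethylsilyl)peroxy]nonyl}-5-methylfuran-2(5H)-one
Product: 12 (3S,4aS,7aS)-3-(7-bromoheptyl)-3,4a-dimethyl-3,4,4a,7a-tetrahydrofuro[3,2-c][1,2]dioxin-6(7H)-one, via hydroperoxide 11 (not isolated)
Conditions: HCl (cat.), MeOH, 0 °C; then Et2NH (0.2 equiv), CF3CH2OH, rt; silica gel chromatography
Reagents that add atoms: none
Why: Acid methanolysis frees the tertiary hydroperoxide, whose amine-generated peroxide anion adds in a 6-exo oxa-Michael fashion to the butenolide on the face that carries the side chain, so the ring fusion is necessarily cis and C7a is set S by C4a; the two C3 epimers are diastereomers and the (3S) compound is separated by chromatography.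

Step 8
Reactants: 12 (3S,4aS,7aS)-3-(7-bromoheptyl)-3,4a-dimethyl-3,4,4a,7a-tetrahydrofuro[3,2-c][1,2]dioxin-6(7H)-one
Product: 14 7-[(3S,4aS,7aS)-3,4a-dimethyl-6-oxohexahydrofuro[3,2-c][1,2]dioxin-3-yl]heptanal, via alkoxysulfonium salt 13 (not isolated)
Conditions: AgBF4, DMSO, rt; then Et3N
Reagents that add atoms: dimethyl sulfoxide, CS(C)=O
Why: Silver-assisted Kornblum oxidation, in which the silver cation abstracts bromide, the DMSO oxygen attacks the primary carbon and Et3N collapses the alkoxysulfonium salt to the aldehyde at room temperature, conditions that spare the dialkyl peroxide and the lactone; no stereocentre is touched.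

Step 9
Reactants: 14 7-[(3S,4aS,7aS)-3,4a-dimethyl-6-oxohexahydrofuro[3,2-c][1,2]dioxin-3-yl]heptanal; 15 diethyl [(2E)-3-phenylprop-2-en-1-yl]phosphonate
Product: 16 plakortolide R, (3S,4aS,7aS)-3,4a-dimethyl-3-[(7E,9E)-10-phenyldeca-7,9-dien-1-yl]-3,4,4a,7a-tetrahydrofuro[3,2-c][1,2]dioxin-6(7H)-one
Conditions: LiN(SiMe3)2 (1.05 equiv), THF, −78 to 0 °C
Reagents that add atoms: none
Why: Horner–Wadsworth–Emmons olefination with the lithiated allylic phosphonate forms the new C=C bond with E geometry and keeps the E styryl bond of the reagent, the low temperature and near-exact stoichiometry sparing the base-sensitive β-peroxy lactone.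

## Compound list

1 | 1,8-dibromooctane | BrCCCCCCCCBr | starting material
2 | 8-bromo-1-nitrooctane | [O-][N+](=O)CCCCCCCCBr | intermediate
3 | 9-bromo-2-nitrononan-1-ol (racemic) | OCC(CCCCCCCBr)[N+](=O)[O-] | intermediate
4 | 9-bromo-2-nitrononyl methanesulfonate (racemic) | CS(=O)(=O)OCC(CCCCCCCBr)[N+](=O)[O-] | intermediate
5 | 9-bromo-2-nitronon-1-ene | C=C(CCCCCCCBr)[N+](=O)[O-] | intermediate
6 | α-angelica lactone, 5-methylfuran-2(3H)-one | CC1=CCC(=O)O1 | starting material
7 | (5S)-5-(9-bromo-2-nitrononyl)-5-methylfuran-2(5H)-one, both epimers at the nitro carbon | C[C@]1(CC(CCCCCCCBr)[N+](=O)[O-])C=CC(=O)O1 | intermediate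
8 | (5S)-5-(9-bromo-2-oxononyl)-5-methylfuran-2(5H)-one | C[C@]1(CC(=O)CCCCCCCBr)C=CC(=O)O1 | intermediate
9 | (5S)-5-(9-bromo-2-methylidenenonyl)-5-methylfuran-2(5H)-one | C[C@]1(CC(=C)CCCCCCCBr)C=CC(=O)O1 | intermediate
10 | (5S)-5-{9-bromo-2-methyl-2-[(triethylsilyl)peroxy]nonyl}-5-methylfuran-2(5H)-one, 1:1 epimers at the peroxide carbon | C[C@]1(CC(C)(CCCCCCCBr)OO[Si](CC)(CC)CC)C=CC(=O)O1 | intermediate
11 | (5S)-5-(9-bromo-2-hydroperoxy-2-methylnonyl)-5-methylfuran-2(5H)-one, 1:1 epimers at the peroxide carbon | C[C@]1(CC(C)(CCCCCCCBr)OO)C=CC(=O)O1 | intermediate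
12 | (3S,4aS,7aS)-3-(7-bromoheptyl)-3,4a-dimethyl-3,4,4a,7a-tetrahydrofuro[3,2-c][1,2]dioxin-6(7H)-one; cis-fused γ-lactone/1,2-dioxane with O1–O2 peroxide, C3 bearing CH3 and the chain, C4a bearing CH3 and lactone oxygen O5, C7a–H bearing O1 | C[C@]1(CCCCCCCBr)C[C@]2(C)OC(=O)C[C@@H]2OO1 | intermediate
13 | ({7-[(3S,4aS,7aS)-3,4a-dimethyl-6-oxohexahydrofuro[3,2-c][1,2]dioxin-3-yl]heptyl}oxy)dimethylsulfonium tetrafluoroborate | C[C@]1(CCCCCCCO[S+](C)C)C[C@]2(C)OC(=O)C[C@@H]2OO1.F[B-](F)(F)F | intermediate
14 | 7-[(3S,4aS,7aS)-3,4a-dimethyl-6-oxohexahydrofuro[3,2-c][1,2]dioxin-3-yl]heptanal | C[C@]1(CCCCCCC=O)C[C@]2(C)OC(=O)C[C@@H]2OO1 | intermediate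
15 | diethyl [(2E)-3-phenylprop-2-en-1-yl]phosphonate (diethyl cinnamylphosphonate) | CCOP(=O)(OCC)C/C=C/c1ccccc1 | starting material
16 | plakortolide R | C[C@]1(CCCCCC/C=C/C=C/c2ccccc2)C[C@]2(C)OC(=O)C[C@@H]2OO1 | target

## Step count and risks

Total steps: 9. Longest linear sequence: 9 (from 1,8-dibromooctane).

The peroxide carbon C3 of 12 (C6 in plakortolide numbering) is not formed selectively; it is obtained by separating two diastereomers in step 7, so that step gives at most about half of the material. The enantiomeric purity of the final product equals that reached in step 3; it is measured at ketone 8.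

Steps most likely to fail:

Step 3 (key vinylogous Michael addition). Risks are α- versus γ-attack, modest ee with an acceptor that has no β-substituent, and base-induced polymerisation of 5. The fallback makes the same bond under auxiliary control, sets out from nitroalkene 5 and comes back at butenolide 7. The lithium enolate (LiN(i-Pr)2, THF, −78 °C) of (2R,5R)-2-tert-butyl-5-methyl-1,3-dioxolan-4-one F1, the pivalaldehyde acetal of (R)-lactic acid, adds to 5 anti to the tert-butyl group and gives (2R,5S)-5-(9-bromo-2-nitrononyl)-2-tert-butyl-5-methyl-1,3-dioxolan-4-one F2. Reduction with i-Bu2AlH (CH2Cl2, −78 °C) gives the lactol (2R,5S)-5-(9-bromo-2-nitrononyl)-2-tert-butyl-5-methyl-1,3-dioxolan-4-ol F3. Wittig reaction of F3 with Ph3P=CHCO2Me in MeOH releases pivalaldehyde and gives methyl (2Z,4S)-13-bromo-4-hydroxy-4-methyl-6-nitrotridec-2-enoate F4, which lactonises with catalytic TsOH to 7.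

Step 6 (hydroperoxysilylation). Risks are competing hydrogen-atom transfer to the butenolide double bond and over-reaction. The fallback is ionic instead of radical, sets out from alkene 9 and comes back at hydroperoxide 11. Anhydrous HBr (CH2Cl2, −78 °C) adds in the Markovnikov sense to give (5S)-5-(2,9-dibromo-2-methylnonyl)-5-methylfuran-2(5H)-one F5. Silver-assisted perhydrolysis (AgO2CCF3, anhydrous H2O2, Et2O, 0 °C) then exchanges only the tertiary bromide for OOH to give 11, which is cyclised with Et2NH in CF3CH2OH as in step 7.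

Step 9 (olefination next to a β-peroxy lactone). The risk is enolisation of the lactone by the phosphonate anion with E1cB opening of the dioxane. The fallback is base-free, sets out from aldehyde 14 and comes back at 16. Methylenation with Zn, CH2Br2 and TiCl4 gives (3S,4aS,7aS)-3,4a-dimethyl-3-(oct-7-en-1-yl)-3,4,4a,7a-tetrahydrofuro[3,2-c][1,2]dioxin-6(7H)-one F6. Cross-metathesis of F6 with (E)-buta-1,3-dien-1-ylbenzene, using the second-generation Hoveyda–Grubbs catalyst [RuCl2(H2IMes)(=CH-C6H4-2-O-i-Pr)] in CH2Cl2 at 40 °C, gives 16.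

## Further compounds

F1 | step 3 | (2R,5R)-2-tert-butyl-5-methyl-1,3-dioxolan-4-one | CC(C)(C)[C@H]1OC(=O)[C@@H](C)O1
F2 | step 3 | (2R,5S)-5-(9-bromo-2-nitrononyl)-2-tert-butyl-5-methyl-1,3-dioxolan-4-one | CC(C)(C)[C@H]1OC(=O)[C@](C)(CC(CCCCCCCBr)[N+](=O)[O-])O1
F3 | step 3 | (2R,5S)-5-(9-bromo-2-nitrononyl)-2-tert-butyl-5-methyl-1,3-dioxolan-4-ol | CC(C)(C)[C@H]1OC(O)[C@](C)(CC(CCCCCCCBr)[N+](=O)[O-])O1
F4 | step 3 | methyl (2Z,4S)-13-bromo-4-hydroxy-4-methyl-6-nitrotridec-2-enoate | COC(=O)/C=C\[C@@](C)(O)CC(CCCCCCCBr)[N+](=O)[O-]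
F5 | step 6 | (5S)-5-(2,9-dibromo-2-methylnonyl)-5-methylfuran-2(5H)-one | C[C@]1(CC(C)(Br)CCCCCCCBr)C=CC(=O)O1
F6 | step 9 | (3S,4aS,7aS)-3,4a-dimethyl-3-(oct-7-en-1-yl)-3,4,4a,7a-tetrahydrofuro[3,2-c][1,2]dioxin-6(7H)-one | C[C@]1(CCCCCCC=C)C[C@]2(C)OC(=O)C[C@@H]2OO1
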